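The earlier runs and the new flask were generated by integration for substances that don't exist; noise was put on by code.

| flask | starting complex | incoming ligand | remark | time |
|---|---|---|---|---|
| birch | 0.25 M | 0.79 equiv | run made earlier |  |
| elm | 0.25 M | 1.3 equiv | run made earlier |  |
| ash | 0.25 M | 1.6 equiv | run made earlier |  |
| ochre | 0.25 M | 1.10 equiv |  | 10 min |
| teal | 0.25 M | 1.40 equiv |  | 10 min |

| run | time / min | complex with two exchanged / % | complex with three exchanged / % | starting complex / % | complex with one exchanged / % |
|---|---|---|---|---|---|
| birch | 1.33 | 1.1 | 0 | 89.4 | 9.7 |
| birch | 3.00 | 3.6 | 0 | 79.1 | 15.0 |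
| birch | 4.00 | 4.4 | 0.1 | 74.4 | 19.8 |
| birch | 6.00 | 7.2 | 1.6 | 68.4 | 22.2 |
| birch | 8.00 | 9.5 | 2.0 | 62.3 | 23.8 |
| elm | 0.667 | 1.4 | 0 | 91.2 | 9.2 |
| elm | 2.00 | 4.3 | 0 | 76.3 | 17.8 |
| elm | 3.00 | 7.2 | 1.3 | 68.7 | 21.7 |
| elm | 5.00 | 13.0 | 3.6 | 56.9 | 24.9 |
| elm | 8.00 | 17.5 | 5.6 | 47.6 | 26.5 |
| ash | 0.667 | 0.7 | 0 | 88.4 | 10.1 |
| ash | 2.00 | 4.5 | 0.7 | 73.4 | 20.5 |
| ash | 3.00 | 9.7 | 2.6 | 62.6 | 23.3 |
| ash | 5.00 | 14.5 | 5.8 | 50.6 | 25.9 |
| ash | 8.00 | 22.9 | 7.9 | 38.9 | 26.6 |

(scatter of a reading: 0.5 percentage points)

- which of these there is most of at the end, counted by the starting complex in it, ochre (starting complex / complex with one exchanged / complex with two exchanged / complex with three exchanged)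
- which of these there is most of at the end, counted by the starting complex in it, teal (starting complex / complex with one exchanged / complex with two exchanged / complex with three exchanged)
- the largest of these amounts at the end, in percent of the starting complex charged, ochre
- the largest of these amounts at the end, in percent of the starting complex charged, teal



- A small charge started it: birch got 0.79 equiv of incoming ligand, while each complex can take 3, so the ligand is the limiting reagent of the full exchange, and I wrote its balance. As the ligand gone I counted the exchanged complexes the runs read, each by the ligands it holds, an estimate that overstates what is left if ligand also sits in anything unread.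
- At 8.00 min that count put what was left at 38.2 % of the charge in birch, 39.8 % in elm and 39.9 % in ash, whatever the charge, which is how a pseudo-first-order loss looks.
- I took the mean, 39.3 %, and so a decay constant of 0.117 /min for c(incoming ligand).
- If c(starting complex) falls in step with c(incoming ligand), its logarithmic loss per equivalent charged should match across runs at one time. The readings gave 0.599, 0.571 and 0.590, mean 0.587.
- Stretched in proportion to time, this gave ochre 44.6 %. That was the weak link, since it kept the ligand at full strength while it was falling.
- So I scaled by the decaying ligand instead and got 0.666, my loss per equivalent, the logarithm of the starting complex lost per equivalent charged by 10 min.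
- Ochre then came to 48.1 % and teal to 39.4 %. Ash, charged with more ligand than teal, read 26.6 % of the complex with one exchanged, 22.9 % of two and 7.9 % of three at 8.00 min, each lower than teal's figure. The complex with two exchanged was still rising there, but carried on at its last slope to 10 min it came to 28.5 %, still lower than teal's figure, so I kept the starting complex as largest in both.
- The forecast named starting complex at 49 % (46 % to 52 %) for ochre and starting complex at 39.5 % (36.5 % to 42.5 %) for teal, on the ground: “So the first step is first order in ligand and essentially irreversible.”
- The flasks gave starting complex at 48.0 % in ochre and starting complex at 39.2 % in teal.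

    starting complex + incoming ligand ⇌ leaving ligand + complex with one exchanged (K = 68.0, k = 0.00760 /M/s)
    complex with one exchanged + incoming ligand ⇌ leaving ligand + complex with two exchanged (K = 12.0, k = 0.0140 /M/s)
    complex with two exchanged + incoming ligand ⇌ leaving ligand + complex with three exchanged (K = 0.690, k = 0.0160 /M/s)
    complex with two exchanged → decomposed reagent (k = 1.70 × 10⁻⁴ /s)
    2 starting complex → homo dimer (k = 5.50 × 10⁻⁵ /M/s)
    starting complex + complex with three exchanged → side product (k = 0.00600 /M/s)

- At 10.0 min in ochre, the forward exchange used starting complex 9.6 times faster than the step to side product. So the route my loss per equivalent counts was carrying the greater part of that loss at the end of ochre.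
- For the neighbour of ochre with 0.660 equiv of incoming ligand, the loss per equivalent gives 64.4 %; that flask held 64.0 %.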